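**Retrosynthetic overview**
- The target is cut back to 6-bromo-1H-indole (13); the C3 and C2 bromines are added last by electrophilic bromination.
- 13 is opened across C3a–C7a and C4–C5 to the N-Boc 2-amino-4-bromofuran 9, which carries a 2-hydroxybut-3-enyl group on nitrogen (furan Diels–Alder, then loss of two waters and of Boc).
- The strategy rests on the benzo ring: N on C7a, Br on C6 and H on C4, C5 and C7. Furan C2, C3, C4, C5 become C7a, C7, C6, C5; the vinyl group supplies C3a and C4; the N–CH2–CH(OH) tether supplies C2 and C3.
- 9 comes from aldehyde 7 and vinylmagnesium bromide; 7 from Weinreb amide 6; 6 from carbamate 4 and bromoacetamide 5; 4 from 4-bromo-2-furoic acid by Curtius rearrangement.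
- Ring order: the carbocycle and the five-membered nitrogen ring close in the same cycloaddition and are aromatised in the same flask.

Key step: step 5

Remark on the chemistry: the carbinol carbon of 9 is made as a racemate, which has no consequence because it becomes the sp2 carbon C3. The Boc group is assumed to leave thermally at the end of the cascade in step 5, so the isolated product of that step is the N–H indole.

**Step 1**
Reactants: 1 4-bromofuran-2-carboxylic acid (4-bromo-2-furoic acid)
Product: 4 tert-butyl (4-bromofuran-2-yl)carbamate, via 4-bromofuran-2-carbonyl azide 2 (not isolated), via 4-bromo-2-isocyanatofuran 3 (not isolated)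
Conditions: (PhO)2P(O)N3, Et3N, t-BuOH, rt then reflux
Reagents that add atoms: diphenylphosphoryl azide, [N-]=[N+]=NP(=O)(Oc1ccccc1)Oc1ccccc1; tert-butanol, CC(C)(C)O
Why: Curtius rearrangement, in which the carboxylate and the phosphoryl azide give acyl azide 2, loss of N2 with migration of the furyl group gives isocyanate 3, and tert-butanol traps it as the Boc carbamate, so the unstable free aminofuran is never formed.

**Step 2**
Reactants: 4 tert-butyl (4-bromofuran-2-yl)carbamate; 5 2-bromo-N-methoxy-N-methylacetamide
Product: 6 tert-butyl (4-bromofuran-2-yl)[2-(methoxy(methyl)amino)-2-oxoethyl]carbamate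
Conditions: NaH, DMF, 0 °C; then 5, 0 °C to rt
Reagents that add atoms: none
Why: N-alkylation (SN2) of the sodium salt of the carbamate with an α-bromo amide, a fast electrophile because of the adjacent carbonyl, while the furyl bromide is inert to NaH.

**Step 3**
Reactants: 6 tert-butyl (4-bromofuran-2-yl)[2-(methoxy(methyl)amino)-2-oxoethyl]carbamate
Product: 7 tert-butyl (4-bromofuran-2-yl)(2-oxoethyl)carbamate
Conditions: i-Bu2AlH (1.2 equiv), THF, −78 °C; aqueous potassium sodium tartrate
Reagents that add atoms: none
Why: Weinreb amide reduction, in which the chelated aluminium hemiaminal holds at −78 °C and releases the aldehyde only on work-up, so over-reduction is avoided and the Boc group and the C–Br bond are untouched.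

**Step 4**
Reactants: 7 tert-butyl (4-bromofuran-2-yl)(2-oxoethyl)carbamate (used crude); 8 vinylmagnesium bromide
Product: 9 tert-butyl (4-bromofuran-2-yl)(2-hydroxybut-3-en-1-yl)carbamate (racemic)
Conditions: CH2=CHMgBr (1.3 equiv), THF, −78 °C; saturated aqueous NH4Cl at −78 °C
Reagents that add atoms: none
Why: 1,2-addition of a vinyl Grignard reagent to the aldehyde, where the new carbinol stereocentre forms without control (racemate, later the sp2 carbon C3) and the cold quench keeps the magnesium alkoxide from attacking the Boc carbonyl.

**Step 5**
Reactants: 9 tert-butyl (4-bromofuran-2-yl)(2-hydroxybut-3-en-1-yl)carbamate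
Product: 13 6-bromo-1H-indole, via oxa-bridged cycloadduct 10 (not isolated), via tert-butyl 6-bromo-3-hydroxyindoline-1-carboxylate 11 (not isolated), via tert-butyl 6-bromo-1H-indole-1-carboxylate 12 (not isolated)
Conditions: o-dichlorobenzene (0.05 M, degassed), microwave, 180 °C, 30 min, sealed vial
Reagents that add atoms: none
Why: Heating makes the furan (diene termini C2 and C5) add across the N-tethered vinyl group in an intramolecular [4+2] cycloaddition that forms C3a–C7a and C4–C5 (10); the carbamate nitrogen then opens the C7a–O bridge bond, the former furan oxygen leaves as water to aromatise the carbocycle (11), the benzylic C3 hydroxyl leaves as a second water to aromatise the pyrrole ring (12), and the N-Boc indole sheds isobutene and CO2 at this temperature. The closest known reaction type is the intramolecular Diels–Alder reaction of N-Boc 2-aminofurans that carry a but-3-enyl or 2-hydroxyalk-3-enyl group on nitrogen, which gives indolines and indoles by the same bridge opening and dehydration. The five-membered nitrogen ring closes because the tether N–CH2–CH(OH) places the internal vinyl carbon on furan C2 (a 5-exo-type closure inside the cycloaddition), and the six-membered carbocycle is the ring made by the 4π+2π combination itself. The stereocentres of 10 and the carbinol centre of 9 are transient and all become sp2 carbons, so no stereocontrol is required. The step needs regioselectivity (bromine at C6, not C5), secured by the three-atom tether, which allows only the orientation that joins the internal alkene carbon to furan C2 so that furan C4–Br becomes indole C6–Br; the C–Br bond should survive because no metal, base or nucleophile is present.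

**Step 6**
Reactants: 13 6-bromo-1H-indole
Product: 15 2,3,6-tribromo-1H-indole, via 3,6-dibromo-1H-indole 14 (not isolated)
Conditions: NBS (2.05 equiv), silica gel, CH2Cl2, 0 °C to rt, dark, N2
Reagents that add atoms: N-bromosuccinimide, O=C1CCC(=O)N1Br
Why: Electrophilic aromatic bromination, in which the first equivalent takes the most nucleophilic position C3 (14), the second attacks C3 again and the 3,3-dibromoindolenine shifts bromine to C2 and loses a proton, the C6 bromine deactivates the benzo ring, and NBS on silica gel is an established reagent for 2,3-dibromination of N–H indoles.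

**Compound list**
1 | 4-bromofuran-2-carboxylic acid | OC(=O)c1cc(Br)co1 | starting material
2 | 4-bromofuran-2-carbonyl azide | [N-]=[N+]=NC(=O)c1cc(Br)co1 | intermediate (not isolated)
3 | 4-bromo-2-isocyanatofuran | O=C=Nc1cc(Br)co1 | intermediate (not isolated)
4 | tert-butyl (4-bromofuran-2-yl)carbamate | CC(C)(C)OC(=O)Nc1cc(Br)co1 | intermediate
5 | 2-bromo-N-methoxy-N-methylacetamide | CON(C)C(=O)CBr | starting material
6 | tert-butyl (4-bromofuran-2-yl)[2-(methoxy(methyl)amino)-2-oxoethyl]carbamate | CC(C)(C)OC(=O)N(CC(=O)N(C)OC)c1cc(Br)co1 | intermediate
7 | tert-butyl (4-bromofuran-2-yl)(2-oxoethyl)carbamate | CC(C)(C)OC(=O)N(CC=O)c1cc(Br)co1 | intermediate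
8 | vinylmagnesium bromide | C=C[Mg]Br | starting material
9 | tert-butyl (4-bromofuran-2-yl)(2-hydroxybut-3-en-1-yl)carbamate, racemic | CC(C)(C)OC(=O)N(CC(O)C=C)c1cc(Br)co1 | intermediate
10 | tert-butyl 6-bromo-3-hydroxy-2,3,3a,4-tetrahydro-5,7a-epoxyindole-1(5H)-carboxylate (oxa-bridged cycloadduct; racemic, mixture of C3 epimers, all stereocentres lost later) | CC(C)(C)OC(=O)N1CC(O)C2CC3OC21C=C3Br | intermediate (not isolated)
11 | tert-butyl 6-bromo-3-hydroxyindoline-1-carboxylate, racemic | CC(C)(C)OC(=O)N1CC(O)c2ccc(Br)cc21 | intermediate (not isolated)
12 | tert-butyl 6-bromo-1H-indole-1-carboxylate | CC(C)(C)OC(=O)n1ccc2ccc(Br)cc21 | intermediate (not isolated)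
13 | 6-bromo-1H-indole | Brc1ccc2cc[nH]c2c1 | intermediate
14 | 3,6-dibromo-1H-indole | Brc1ccc2c(Br)c[nH]c2c1 | intermediate (not isolated)
15 | 2,3,6-tribromo-1H-indole | Brc1ccc2c(Br)c(Br)[nH]c2c1 | target

**Step count**
Total steps: 6. Longest linear sequence: 6 steps (from 1).

**Steps most likely to fail**

1. Step 5. The Boc group may leave, or the free hydroxyl may cyclise onto the carbamate, before the cycloaddition has taken place; either would divert the labile aminofuran away from the cascade, and the second dehydration may also stall. The fallback sets out from 4 and comes back at 13, reaching the indole through the indoline oxidation level without a tether hydroxyl. Alkylation of 4 with 4-bromobut-1-ene (NaH, DMF) should give tert-butyl but-3-en-1-yl(4-bromofuran-2-yl)carbamate F1. Heating F1 in toluene at 150–165 °C in a sealed tube should give the oxa-bridged cycloadduct F2, which is not isolated. Bridge opening and loss of one water then lead to tert-butyl 6-bromoindoline-1-carboxylate F3, in which the Boc group is expected to hold. CF3CO2H in CH2Cl2 should give 6-bromoindoline F4, and MnO2 in CH2Cl2 should dehydrogenate it to 13.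

2. Step 6. Bromination may run on into the benzo ring, adventitious water may oxidise C2 to oxindole-type products, and the light- and acid-sensitive N–H dibromoindole may decompose on silica. The fallback sets out from 13 and comes back at 15, placing the two bromines one at a time on the N-protected indole. Boc2O with DMAP in MeCN should return 12. Deprotonation at C2 with LDA in THF at −78 °C and quenching with BrCl2C–CCl2Br should give tert-butyl 2,6-dibromo-1H-indole-1-carboxylate F5. NBS in DMF should then brominate C3 to tert-butyl 2,3,6-tribromo-1H-indole-1-carboxylate F6. K2CO3 in MeOH at rt should remove the carbamate to give 15.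

3. Step 4. The α-amino aldehyde may enolise or self-condense under the basic Grignard reagent, and the magnesium alkoxide may attack the Boc carbonyl (carbamate transfer or oxazolidinone closure). The fallback sets out from 6 and comes back at 9, avoiding the aldehyde by forming the carbinol through reduction. Addition of 8 to Weinreb amide 6 in THF at −78 to 0 °C, with an inverse quench into cold dilute acid, should give tert-butyl (4-bromofuran-2-yl)(2-oxobut-3-en-1-yl)carbamate F7. F7 is kept cold and reduced at once with NaBH4 and CeCl3·7H2O in MeOH at −78 °C (Luche 1,2-reduction) to give 9.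

**Further compounds**
F1 | step 5 | tert-butyl but-3-en-1-yl(4-bromofuran-2-yl)carbamate | CC(C)(C)OC(=O)N(CCC=C)c1cc(Br)co1
F2 | step 5 | tert-butyl 6-bromo-2,3,3a,4-tetrahydro-5,7a-epoxyindole-1(5H)-carboxylate (oxa-bridged cycloadduct, racemic, not isolated) | CC(C)(C)OC(=O)N1CCC2CC3OC21C=C3Br
F3 | step 5 | tert-butyl 6-bromoindoline-1-carboxylate | CC(C)(C)OC(=O)N1CCc2ccc(Br)cc21
F4 | step 5 | 6-bromoindoline | Brc1ccc2c(c1)NCC2
F5 | step 6 | tert-butyl 2,6-dibromo-1H-indole-1-carboxylate | CC(C)(C)OC(=O)n1c(Br)cc2ccc(Br)cc21
F6 | step 6 | tert-butyl 2,3,6-tribromo-1H-indole-1-carboxylate | CC(C)(C)OC(=O)n1c(Br)c(Br)c2ccc(Br)cc21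
F7 | step 4 | tert-butyl (4-bromofuran-2-yl)(2-oxobut-3-en-1-yl)carbamate | CC(C)(C)OC(=O)N(CC(=O)C=C)c1cc(Br)co1
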